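**Plan**

- Retrosynthesis: remove the C6 angelate and the C2/C10 acetates, open the 8,9-epoxide to the C8=C9 alkene and return C10 to the ketone. Then excise C9 (cut C8–C9 and C9–C10), which contracts the cycloheptenone to a trans-hydrindanone C10=C8 silyl enol ether. Further cuts: C7=C8 (metathesis), C5–C6 (aldol), C4–isopropyl, C1–CH3 (cuprate), C1–C10 (dithiane).
- Enabling feature: in the seven-membered ring C1–C10–C9–C8–C7–C6–C5 the C10 oxygen lies between quaternary C1 and C9=C8(CH3). Without C9 this is a six-ring ketone that can enolise only toward the methyl-bearing C8.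
- Forward order: five-membered ring (C1–C5) from 3-ethoxycyclopentenone, six-membered ring by ring-closing metathesis, seven-membered ring by one-carbon insertion, then C10 reduction, epoxidation and the three acylations.
- Stereochemistry: C2 from a lipase resolution; C1 by cuprate addition anti to O-2; C5/C6 by an anti aldol on the face away from C10; C4 by addition anti to the C5 branch; C10 by chelation-controlled syn reduction from 2-OH; C8/C9 by hydroxyl-directed epoxidation; the Z alkene comes from angelic acid.

Key step: step 15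

Numbering and faces: C1 quaternary C–CH3, C2 CH–OAc, C3 CH2, C4 C(OH)(i-Pr), C5 ring-fusion CH, C6 CH–O-angeloyl, C7 CH2, C8 C–CH3 (epoxide), C9 epoxide CH, C10 CH–OAc. α is the face of the C1 methyl (4-OH is α); β is the opposite face (H-5, O-2, O-6, O-10, epoxide O, isopropyl).

Assumption: the lipase in step 2 is taken to acetylate the (R)-alcohol, as is usual for cyclic α-hydroxy ketones, so that unreacted alcohol is (S); the sense has to be confirmed on first use.

**Route**

Step 1
Reactants: 1 3-ethoxycyclopent-2-en-1-one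
Product: 2 (±)-3-ethoxy-5-hydroxycyclopent-2-en-1-one
Conditions: KHMDS, THF, –78 °C; 2-(phenylsulfonyl)-3-phenyloxaziridine, –78 °C; AcOH quench
Reagents that add atoms: 2-(phenylsulfonyl)-3-phenyloxaziridine, O=S(=O)(N1OC1c1ccccc1)c1ccccc1
Why: Kinetic α′-deprotonation of the vinylogous ester and Davis oxaziridine hydroxylation of the potassium enolate should install the future C2 oxygen, racemic at this stage.

Step 2
Reactants: 2 (±)-3-ethoxy-5-hydroxycyclopent-2-en-1-one
Product: 3 (S)-3-ethoxy-5-hydroxycyclopent-2-en-1-one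
Conditions: Amano lipase PS, vinyl acetate, t-BuOMe, 30 °C, stopped near half conversion; chromatography
Reagents that add atoms: none
Why: Lipase-catalysed kinetic resolution by enantioselective transesterification should acetylate the (R)-alcohol and leave the (S)-alcohol, which fixes C2 and with it the absolute configuration of the whole route.

Step 3
Reactants: 3 (S)-3-ethoxy-5-hydroxycyclopent-2-en-1-one
Product: 4 (S)-5-(tert-butyldimethylsilyloxy)-3-ethoxycyclopent-2-en-1-one
Conditions: TBSCl, imidazole, DMF, 0 °C to rt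
Reagents that add atoms: tert-butyldimethylsilyl chloride, CC(C)(C)[Si](C)(C)Cl
Why: Imidazole-mediated silylation of the secondary α-hydroxyl gives the bulky silyl ether that later directs the cuprate.

Step 4
Reactants: 4 (S)-5-(tert-butyldimethylsilyloxy)-3-ethoxycyclopent-2-en-1-one; 5 1,3-dithiane
Product: 7 (S)-4-(tert-butyldimethylsilyloxy)-3-(1,3-dithian-2-yl)cyclopent-2-en-1-one, via carbinol adduct 6 (not isolated)
Conditions: 5, n-BuLi, THF, –30 °C; 4, –78 °C; then 1 M aq. HCl, THF, 0 °C
Reagents that add atoms: water, O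
Why: Stork–Danheiser transposition: 1,2-addition of the Corey–Seebach dithiane anion to the vinylogous ester carbonyl, then acid hydrolysis of the enol ether and loss of water, should place the C10 carbon on C1 and move the carbonyl to C4 without touching C2.

Step 5
Reactants: 7 (S)-4-(tert-butyldimethylsilyloxy)-3-(1,3-dithian-2-yl)cyclopent-2-en-1-one
Product: 8 trimethylsilyl enol ether of the methyl adduct (C1 methyl α, O-2 β)
Conditions: MeLi, CuI, Et2O/THF, 0 °C; TMSCl, 7, –78 to –40 °C; Et3N, pentane, filtration
Reagents that add atoms: lithium dimethylcuprate, [Li+].C[Cu-]C; chlorotrimethylsilane, C[Si](C)(C)Cl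
Why: TMSCl-accelerated Gilman cuprate 1,4-addition to the β,β-disubstituted enone should deliver methyl anti to the adjacent silyloxy group, setting quaternary C1, and trap the C4/C5 enolate regiospecifically.

Step 6
Reactants: 8 trimethylsilyl enol ether of the methyl adduct; 9 acrolein
Product: 12 anti-aldol adduct (C4 ketone with 6-OH and C7 vinyl), via lithium enolate 10 (not isolated), via chlorozinc enolate 11 (not isolated)
Conditions: MeLi, THF, 0 °C; ZnCl2, –78 °C; 9, –78 °C; aq. NH4Cl
Reagents that add atoms: none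
Why: Regiospecific enolate regeneration, transmetalation to zinc and aldol addition through a closed Zimmerman–Traxler chair should give the anti aldol (C6) from the ring (E)-enolate, with the aldehyde attacking C5 on the methyl face, away from the dithianyl group (C5–C6 bond α, trans to C10).

Step 7
Reactants: 12 anti-aldol adduct
Product: 13 6-O-benzyloxymethyl (BOM) ether of 12
Conditions: BOMCl, i-Pr2NEt, n-Bu4NI (cat.), CH2Cl2, 0 °C to rt
Reagents that add atoms: benzyl chloromethyl ether, ClCOCc1ccccc1
Why: Alkoxymethylation with an α-chloro ether and a hindered amine protects O-6 without the strong base that would cause retro-aldol or elimination.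

Step 8
Reactants: 13 6-O-BOM ketone
Product: 14 C4 tertiary alcohol (isopropyl β, OH α)
Conditions: i-PrMgCl·LiCl, LaCl3·2LiCl, THF, 0 °C; aq. NH4Cl
Reagents that add atoms: isopropylmagnesium chloride, CC(C)[Mg]Cl
Why: Lanthanide-promoted Grignard 1,2-addition should outpace enolisation and enter from the β face, anti to the α-oriented C5 branch held in a C4=O/O-6 chelate and to the pseudo-axial C1 methyl.

Step 9
Reactants: 14 C4 tertiary alcohol
Product: 15 4-O-triethylsilyl ether of 14
Conditions: TESOTf, 2,6-lutidine, CH2Cl2, –78 to 0 °C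
Reagents that add atoms: triethylsilyl trifluoromethanesulfonate, CC[Si](CC)(CC)OS(=O)(=O)C(F)(F)F
Why: Silyl triflate silylation caps the hindered tertiary alcohol so that it cannot ionise under the Lewis-acidic iron(III) step.

Step 10
Reactants: 15 4-O-triethylsilyl ether
Product: 16 C10 aldehyde
Conditions: MeI, CaCO3, MeCN/H2O 9:1, 45 °C
Reagents that add atoms: water, O
Why: Alkylative dithioacetal hydrolysis (S-methylation, then hydrolysis of the sulfonium) should unmask the non-enolisable aldehyde under near-neutral conditions that spare the silyl ethers, the BOM acetal and the vinyl group.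

Step 11
Reactants: 16 C10 aldehyde
Product: 17 C10 allylic alcohol (both C10 epimers)
Conditions: isopropenylmagnesium bromide, THF, –78 to 0 °C; aq. NH4Cl
Reagents that add atoms: isopropenylmagnesium bromide, CC(=C)[Mg]Br
Why: Grignard 1,2-addition to the neopentyl aldehyde brings in C8 with its methyl group; the carbinol configuration is irrelevant because it is oxidised next.

Step 12
Reactants: 17 C10 allylic alcohol
Product: 18 isopropenyl ketone (C10 ketone, diene for metathesis)
Conditions: Dess–Martin periodinane, CH2Cl2, 0 °C to rt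
Reagents that add atoms: none
Why: Dess–Martin oxidation converts both carbinol epimers into the single C10 ketone under mild conditions.

Step 13
Reactants: 18 isopropenyl ketone
Product: 19 trans-hydrindenone (C10 ketone, C7=C8 methyl enone)
Conditions: Grubbs second-generation catalyst (5 mol%), CH2Cl2, 40 °C
Reagents that add atoms: none
Why: Ring-closing olefin metathesis between the C7 vinyl group and the isopropenyl ketone should form C7=C8 and the six-membered ring; the trans arrangement of the two branches on the cyclopentane gives the trans ring fusion.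

Step 14
Reactants: 19 trans-hydrindenone
Product: 20 trans-hydrindanone triethylsilyl enol ether (C10=C8)
Conditions: RhCl(PPh3)3 (2 mol%), Et3SiH, benzene, 60 °C
Reagents that add atoms: triethylsilane, CC[SiH](CC)CC
Why: Rhodium-catalysed 1,4-hydrosilylation of the enone with a monohydrosilane should deliver hydride to C7 and silicon to oxygen, giving the tetrasubstituted C10=C8 enol ether directly and regiospecifically.

Step 15
Reactants: 20 trans-hydrindanone triethylsilyl enol ether; 21 diiodomethane
Product: 24 trans-hydroazulenone (C10 ketone, C8=C9 methyl enone), via siloxycyclopropane 22 (not isolated), via β-chloro ketone 23 (not isolated)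
Conditions: Et2Zn, CH2I2, toluene, 0 °C to rt; then FeCl3, pyridine, DMF, 0 °C to rt; then NaOAc, MeOH, 65 °C
Reagents that add atoms: none
Why: The zinc carbenoid EtZnCH2I (Furukawa variant of the Simmons–Smith reaction) should transfer the CH2 of 21 to the electron-rich C10=C8 enol ether in a concerted [2+1] addition that closes the three-membered ring C8–C9–C10; the face is immaterial because both cyclopropane stereocentres are transient. Iron(III) chloride then oxidises the siloxycyclopropane by single-electron transfer, the oxygen-bearing C10 radical cation undergoes β-scission of the internal C8–C10 bond to the C10 ketone and the tertiary C8 radical, and a second FeCl3 caps this as the β-chloro ketone 23 (Ito–Saegusa ring enlargement). The seven-membered ring therefore arises by fragmentation of the bicyclo[4.1.0] bond rather than by an end-to-end closure, and acetate removes HCl by E1cB to leave the conjugated C8=C9 enone. No stereocentre is formed in 24, and C1, C2, C4, C5 and C6 are spectators. The selectivity needed is regiochemical: C1 is quaternary, so the ketone can only be an enol ether toward C8 and C9 is inserted between C8 and C10, while the tertiary radical at C8 favours internal over external bond cleavage. The closest known case is the conversion of 1-siloxy-2-methylcyclohexene into 3-methylcyclohept-2-enone by the same three operations.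

Step 16
Reactants: 24 trans-hydroazulenone
Product: 25 2,4-diol enone (6-O-BOM retained)
Conditions: 48% aq. HF, MeCN, 0 °C to rt
Reagents that add atoms: none
Why: Acidic fluoride desilylation should remove the secondary TBS and tertiary TES ethers without exposing the β-hydroxy ketone to base (no retro-aldol) and without cleaving the BOM acetal.

Step 17
Reactants: 25 2,4-diol enone
Product: 26 2,4,10-triol (10-OH β, syn to 2-OH)
Conditions: Et2BOMe, THF/MeOH 4:1, –78 °C; NaBH4; AcOH; MeOH co-evaporation
Reagents that add atoms: none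
Why: Narasaka–Prasad reduction: the boron chelate between O-2 and the C10 carbonyl should be attacked by external borohydride from the side of the C1 methyl, away from the ring body, giving the 2,10-syn diol by 1,2-reduction.

Step 18
Reactants: 26 2,4,10-triol
Product: 27 8β,9β-epoxy triol
Conditions: VO(acac)2 (cat.), t-BuOOH (decane solution), CH2Cl2, 0 °C to rt
Reagents that add atoms: tert-butyl hydroperoxide, CC(C)(C)OO
Why: Vanadium-catalysed hydroxyl-directed epoxidation should deliver oxygen to the C8=C9 alkene on the face of the allylic 10-OH (and of the syn 2-OH), giving the cis epoxy alcohol and setting C8 and C9.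

Step 19
Reactants: 27 8β,9β-epoxy triol
Product: 28 2,10-diacetate (4-OH free, 6-O-BOM)
Conditions: Ac2O, pyridine, DMAP (cat.), CH2Cl2, rt
Reagents that add atoms: acetic anhydride, CC(=O)OC(C)=O
Why: DMAP-catalysed acyl transfer should esterify both secondary hydroxyls while the hindered tertiary 4-OH stays free.

Step 20
Reactants: 28 2,10-diacetate
Product: 29 6-alcohol (2,10-diacetoxy-8,9-epoxy-4,6-diol)
Conditions: H2 (1 atm), Pd(OH)2/C, EtOAc, rt
Reagents that add atoms: none
Why: Hydrogenolysis of the benzylic C–O bond should release the hemiformal, which collapses to the 6-alcohol; no alkene is present and the non-benzylic epoxide and the acetates are inert under these neutral conditions.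

Step 21
Reactants: 29 6-alcohol; 30 angelic acid
Product: 31 CNP0170993.1
Conditions: 30, 2,4,6-trichlorobenzoyl chloride, Et3N, toluene, rt; then 29, 75 °C
Reagents that add atoms: none
Why: Yamaguchi esterification: the preformed mixed anhydride should acylate the hindered secondary 6-OH at the unhindered angeloyl carbonyl, omission of DMAP avoids Z-to-E isomerisation to the tiglate, and the tertiary 4-OH does not react.

**Compound list**

1 | 3-ethoxycyclopent-2-en-1-one | CCOC1=CC(=O)CC1 | starting material
2 | (±)-3-ethoxy-5-hydroxycyclopent-2-en-1-one | CCOC1=CC(=O)C(O)C1 | intermediate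
3 | (S)-3-ethoxy-5-hydroxycyclopent-2-en-1-one | CCOC1=CC(=O)[C@@H](O)C1 | intermediate
4 | (S)-5-(tert-butyldimethylsilyloxy)-3-ethoxycyclopent-2-en-1-one | CCOC1=CC(=O)[C@@H](O[Si](C)(C)C(C)(C)C)C1 | intermediate
5 | 1,3-dithiane | C1CSCSC1 | starting material
6 | 1-(1,3-dithian-2-yl)-3-ethoxy-5-(tert-butyldimethylsilyloxy)cyclopent-2-en-1-ol (formed as lithium alkoxide, carbinol epimers) | CCOC1=CC(O)(C2SCCCS2)[C@@H](O[Si](C)(C)C(C)(C)C)C1 | intermediate (not isolated)
7 | (S)-4-(tert-butyldimethylsilyloxy)-3-(1,3-dithian-2-yl)cyclopent-2-en-1-one | O=C1C=C(C2SCCCS2)[C@@H](O[Si](C)(C)C(C)(C)C)C1 | intermediate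
8 | 4-(tert-butyldimethylsilyloxy)-3-(1,3-dithian-2-yl)-3-methyl-1-(trimethylsilyloxy)cyclopent-1-ene; methyl trans to the silyloxy group (C1 Me α, O-2 β) | C[Si](C)(C)OC1=C[C@@](C)(C2SCCCS2)[C@@H](O[Si](C)(C)C(C)(C)C)C1 | intermediate
9 | acrolein | C=CC=O | starting material
10 | lithium enolate of the methyl adduct (C4–O–Li, C4=C5) | [Li]OC1=C[C@@](C)(C2SCCCS2)[C@@H](O[Si](C)(C)C(C)(C)C)C1 | intermediate (not isolated)
11 | chlorozinc enolate of the methyl adduct | Cl[Zn]OC1=C[C@@](C)(C2SCCCS2)[C@@H](O[Si](C)(C)C(C)(C)C)C1 | intermediate (not isolated)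
12 | 4-(tert-butyldimethylsilyloxy)-3-(1,3-dithian-2-yl)-2-(1-hydroxyprop-2-enyl)-3-methylcyclopentan-1-one; C5–C6 bond α (trans to dithianyl), 6-OH anti to C1 (anti aldol) | O=C1C[C@H](O[Si](C)(C)C(C)(C)C)[C@](C)(C2SCCCS2)[C@H]1[C@@H](O)C=C | intermediate
13 | 6-O-benzyloxymethyl ether of 12 | O=C1C[C@H](O[Si](C)(C)C(C)(C)C)[C@](C)(C2SCCCS2)[C@H]1[C@@H](OCOCc3ccccc3)C=C | intermediate
14 | C4 tertiary alcohol: 1-isopropylcyclopentan-1-ol from 13; isopropyl β, OH α (cis to the C5 branch) | CC(C)[C@]1(O)C[C@H](O[Si](C)(C)C(C)(C)C)[C@](C)(C2SCCCS2)[C@H]1[C@@H](OCOCc3ccccc3)C=C | intermediate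
15 | 4-O-triethylsilyl ether of 14 | CC(C)[C@]1(O[Si](CC)(CC)CC)C[C@H](O[Si](C)(C)C(C)(C)C)[C@](C)(C2SCCCS2)[C@H]1[C@@H](OCOCc3ccccc3)C=C | intermediate
16 | C10 aldehyde (formyl on quaternary C1, β) | CC(C)[C@]1(O[Si](CC)(CC)CC)C[C@H](O[Si](C)(C)C(C)(C)C)[C@](C)(C=O)[C@H]1[C@@H](OCOCc2ccccc2)C=C | intermediate
17 | C10 allylic alcohol, 1-hydroxy-2-methylprop-2-enyl on C1 (C10 epimers) | CC(C)[C@]1(O[Si](CC)(CC)CC)C[C@H](O[Si](C)(C)C(C)(C)C)[C@](C)(C(O)C(C)=C)[C@H]1[C@@H](OCOCc2ccccc2)C=C | intermediate
18 | isopropenyl ketone, 2-methylprop-2-enoyl on C1 | CC(C)[C@]1(O[Si](CC)(CC)CC)C[C@H](O[Si](C)(C)C(C)(C)C)[C@](C)(C(=O)C(C)=C)[C@H]1[C@@H](OCOCc2ccccc2)C=C | intermediate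
19 | trans-fused hydrindenone: C10 ketone, C7=C8 with 8-methyl, 6-OBOM β, 1-Me α, H-5 β, 2-OTBS β, 4-OTES α, 4-isopropyl β | c1ccccc1COCO[C@H]2C=C(C)C(=O)[C@@]3(C)[C@@H](O[Si](C)(C)C(C)(C)C)C[C@@](O[Si](CC)(CC)CC)(C(C)C)[C@H]23 | intermediate
20 | trans-hydrindanone triethylsilyl enol ether (C10=C8), other groups as in 19 | c1ccccc1COCO[C@H]2CC(C)=C(O[Si](CC)(CC)CC)[C@@]3(C)[C@@H](O[Si](C)(C)C(C)(C)C)C[C@@](O[Si](CC)(CC)CC)(C(C)C)[C@H]23 | intermediate (key-step precursor)
21 | diiodomethane | ICI | starting material
22 | siloxycyclopropane: C9 methylene bridging C8 and C10 (cyclopropane face not defined) | c1ccccc1COCO[C@H]2CC3(C)CC3(O[Si](CC)(CC)CC)[C@@]4(C)[C@@H](O[Si](C)(C)C(C)(C)C)C[C@@](O[Si](CC)(CC)CC)(C(C)C)[C@H]24 | intermediate (not isolated)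
23 | β-chloro ketone: seven-membered C10 ketone with 8-chloro-8-methyl (C8 epimers) | c1ccccc1COCO[C@H]2CC(C)(Cl)CC(=O)[C@@]3(C)[C@@H](O[Si](C)(C)C(C)(C)C)C[C@@](O[Si](CC)(CC)CC)(C(C)C)[C@H]23 | intermediate (not isolated)
24 | trans-fused hydroazulenone: C10 ketone, C8=C9 with 8-methyl, 6-OBOM, 2-OTBS, 4-OTES | c1ccccc1COCO[C@H]2CC(C)=CC(=O)[C@@]3(C)[C@@H](O[Si](C)(C)C(C)(C)C)C[C@@](O[Si](CC)(CC)CC)(C(C)C)[C@H]23 | intermediate (key-step product)
25 | 2β,4α-dihydroxy enone, 6-OBOM | c1ccccc1COCO[C@H]2CC(C)=CC(=O)[C@@]3(C)[C@@H](O)C[C@@](O)(C(C)C)[C@H]23 | intermediate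
26 | 2β,4α,10β-triol with C8=C9, 6-OBOM | c1ccccc1COCO[C@H]2CC(C)=C[C@@H](O)[C@@]3(C)[C@@H](O)C[C@@](O)(C(C)C)[C@H]23 | intermediate
27 | 8β,9β-epoxy-2β,4α,10β-triol, 6-OBOM | c1ccccc1COCO[C@H]2C[C@@]3(C)O[C@H]3[C@@H](O)[C@@]4(C)[C@@H](O)C[C@@](O)(C(C)C)[C@H]24 | intermediate
28 | 2β,10β-diacetoxy-8β,9β-epoxy-4α-ol, 6-OBOM | c1ccccc1COCO[C@H]2C[C@@]3(C)O[C@H]3[C@@H](OC(C)=O)[C@@]4(C)[C@@H](OC(C)=O)C[C@@](O)(C(C)C)[C@H]24 | intermediate
29 | 2β,10β-diacetoxy-8β,9β-epoxy-4α,6β-diol | O[C@H]1C[C@@]2(C)O[C@H]2[C@@H](OC(C)=O)[C@@]2(C)[C@@H](OC(C)=O)C[C@@](O)(C(C)C)[C@H]12 | intermediate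
30 | angelic acid, (Z)-2-methylbut-2-enoic acid | C/C=C(/C)C(=O)O | starting material
31 | CNP0170993.1 | C/C=C(/C)C(=O)O[C@H]1C[C@@]2(C)O[C@H]2[C@@H](OC(C)=O)[C@@]2(C)[C@@H](OC(C)=O)C[C@@](O)(C(C)C)[C@H]12 | target

**Count and risks**

Total step count: 21. Longest linear sequence: 21 steps (from 1).

Steps most likely to fail:

1. Step 8. Enolisation or β-hydride reduction of the crowded C4 ketone by the secondary Grignard reagent may outrun addition, and the β-oxygen substituents could then be lost by elimination. The fallback sets out from 13 and uses a smaller sp2 nucleophile without a transferable β-hydrogen, with the alkene saturated later. Isopropenylmagnesium bromide with CeCl3 should give the isopropenyl carbinol F1, and TESOTf/2,6-lutidine its silyl ether F2. MeI/CaCO3 then gives the aldehyde F3, isopropenylmagnesium bromide the allylic alcohol F4, and Dess–Martin oxidation the dienone F5. Ring-closing metathesis should give the cyclohexenone F6, because the C4 isopropenyl group is hindered and could only close to a trans-fused bicyclo[3.3.0]octene. Hydrogenation over Pd/C in EtOAc with pyridine (which suppresses hydrogenolysis of the BOM ether) should saturate the ring alkene and the isopropenyl group to the ketone F7. TESOTf/Et3N converts F7 into the enol ether, and the route is rejoined at 20.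

2. Step 15. Methylene transfer to the hindered tetrasubstituted enol ether may stall. Under iron(III) the siloxycyclopropane may also open by protonation instead of oxidation, giving the gem-dimethyl ketone without ring enlargement, with loss of silyl or acetal groups. The fallback keeps the same two bonds (C8–C9 and C9–C10) but uses a free halocarbene and a thermal ring opening. From 20, CHBr3/KOt-Bu in pentane at –20 °C should give the dibromocyclopropane F8. Warming in toluene with pyridine should open the internal bond with loss of bromotriethylsilane to the 9-bromo enone F9. Hydrodebromination with Pd(PPh3)4/Bu3SnH returns to the route at 24.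

3. Step 17. The boron chelate may expose the other carbonyl face, so that hydride is delivered from the β side and the 10α-epimer forms. The fallback replaces substrate control by reagent control before desilylation. From 24, CBS reduction with the (S)-methyl oxazaborolidine and catecholborane in toluene at –78 °C (quaternary C1 as the large group, the alkenyl C9 as the small group) should give the 10β-allylic alcohol F10 with both silyl ethers in place. Buffered HF·pyridine in THF then removes both silyl groups, and the route is rejoined at 26.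

**Further compounds**

F1 | step 8 | C4 isopropenyl carbinol (isopropenyl β, OH α) | CC(=C)[C@]1(O)C[C@H](O[Si](C)(C)C(C)(C)C)[C@](C)(C2SCCCS2)[C@H]1[C@@H](OCOCc3ccccc3)C=C
F2 | step 8 | 4-O-triethylsilyl ether of F1 | CC(=C)[C@]1(O[Si](CC)(CC)CC)C[C@H](O[Si](C)(C)C(C)(C)C)[C@](C)(C2SCCCS2)[C@H]1[C@@H](OCOCc3ccccc3)C=C
F3 | step 8 | C10 aldehyde with C4 isopropenyl | CC(=C)[C@]1(O[Si](CC)(CC)CC)C[C@H](O[Si](C)(C)C(C)(C)C)[C@](C)(C=O)[C@H]1[C@@H](OCOCc2ccccc2)C=C
F4 | step 8 | C10 allylic alcohol with C4 isopropenyl (C10 epimers) | CC(=C)[C@]1(O[Si](CC)(CC)CC)C[C@H](O[Si](C)(C)C(C)(C)C)[C@](C)(C(O)C(C)=C)[C@H]1[C@@H](OCOCc2ccccc2)C=C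
F5 | step 8 | isopropenyl ketone with C4 isopropenyl | CC(=C)[C@]1(O[Si](CC)(CC)CC)C[C@H](O[Si](C)(C)C(C)(C)C)[C@](C)(C(=O)C(C)=C)[C@H]1[C@@H](OCOCc2ccccc2)C=C
F6 | step 8 | trans-hydrindenone with C4 isopropenyl | c1ccccc1COCO[C@H]2C=C(C)C(=O)[C@@]3(C)[C@@H](O[Si](C)(C)C(C)(C)C)C[C@@](O[Si](CC)(CC)CC)(C(C)=C)[C@H]23
F7 | step 8 | saturated trans-hydrindanone with C4 isopropyl (C8 epimers) | c1ccccc1COCO[C@H]2CC(C)C(=O)[C@@]3(C)[C@@H](O[Si](C)(C)C(C)(C)C)C[C@@](O[Si](CC)(CC)CC)(C(C)C)[C@H]23
F8 | step 15 | 9,9-dibromo siloxycyclopropane | c1ccccc1COCO[C@H]2CC3(C)C(Br)(Br)C3(O[Si](CC)(CC)CC)[C@@]4(C)[C@@H](O[Si](C)(C)C(C)(C)C)C[C@@](O[Si](CC)(CC)CC)(C(C)C)[C@H]24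
F9 | step 15 | 9-bromo hydroazulenone (C10 ketone, C8=C9) | c1ccccc1COCO[C@H]2CC(C)=C(Br)C(=O)[C@@]3(C)[C@@H](O[Si](C)(C)C(C)(C)C)C[C@@](O[Si](CC)(CC)CC)(C(C)C)[C@H]23
F10 | step 17 | 10β-allylic alcohol with 2-OTBS and 4-OTES | c1ccccc1COCO[C@H]2CC(C)=C[C@@H](O)[C@@]3(C)[C@@H](O[Si](C)(C)C(C)(C)C)C[C@@](O[Si](CC)(CC)CC)(C(C)C)[C@H]23
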